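The route rests on cutting the tetramethylcyclohexanetrione ring at two bonds, C-2–C-1(=O) and C-3(=O)–C-4(Me2). What stays on the arene side is C-2 as a methylene, the C-3 carbonyl, the benzylic methine and the ortho phenol oxygen beside the C-methyl group. These atoms form the C-3, C-2, C-4, O-1 chain of a 4-(2-phenylethyl)dihydrocoumarin lactone ring. In one flask the lithium enolate of methyl 2,2,4-trimethyl-3-oxopentanoate opens this lactone at its carbonyl. The new ketone, enolised at the old lactone methylene, then cyclises on the ester, so the whole triketone ring appears beside an untouched stereocentre. The precursor is the (4S)-5,7-dibenzyloxy-8-methyl lactone, made by asymmetric copper hydride reduction of a Pechmann coumarin.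

Key step: step 5

Assumption: lactonisation in step 1 is taken to involve the hydroxyl beside the C-methyl group (any 6-methyl isomer is removed when 4 is crystallised and would in any case lead to the same 12), and the ligand antipode that delivers 4S in step 3 is settled by a pilot run, both antipodes being commercial.

Step 1
Reactants: 1 2-methylphloroglucinol (2-methylbenzene-1,3,5-triol); 2 ethyl 3-oxo-5-phenylpentanoate
Product: 3 5,7-dihydroxy-8-methyl-4-(2-phenylethyl)-2H-chromen-2-one
Conditions: CF3CO2H, reflux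
Reagents that add atoms: none
Why: Pechmann condensation, in which a free ring carbon of 1 attacks the protonated ketone of 2 and loss of water plus lactonisation through an ortho hydroxyl give the coumarin, the phloroglucinol ring being so much more nucleophilic than the phenyl ring of 2 that self-cyclisation of the keto ester should not compete.

Step 2
Reactants: 3 5,7-dihydroxy-8-methyl-4-(2-phenylethyl)-2H-chromen-2-one
Product: 4 5,7-bis(benzyloxy)-8-methyl-4-(2-phenylethyl)-2H-chromen-2-one
Conditions: BnBr (2.5 equiv), K2CO3 (3 equiv), DMF, 60 °C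
Reagents that add atoms: benzyl bromide, BrCc1ccccc1
Why: Williamson ether synthesis on both phenoxides, to which the lactone is inert, benzyl being chosen because it survives hydride, boron and enolate chemistry and leaves later under neutral hydrogenolysis.

Step 3
Reactants: 4 5,7-bis(benzyloxy)-8-methyl-4-(2-phenylethyl)-2H-chromen-2-one
Product: 6 (4S)-5,7-bis(benzyloxy)-8-methyl-4-(2-phenylethyl)chroman-2-one, via boron enolate 5 (not isolated)
Conditions: CuCl (5 mol %), NaOt-Bu (5 mol %), (R)-DTBM-SEGPHOS (5.5 mol %), pinacolborane (1.5 equiv), toluene, rt; aq NH4Cl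
Reagents that add atoms: none
Why: Asymmetric conjugate reduction run as a copper hydride catalysed 1,4-hydroboration, in which the bisphosphine-bound CuH delivers hydride to one face of C-4 and so sets 4S, while the boron enolate 5 shields the aryl lactone from further reduction until work-up protonates the non-stereogenic C-3.

Step 4
Reactants: 7 2,2,4,4-tetramethylcyclobutane-1,3-dione
Product: 8 methyl 2,2,4-trimethyl-3-oxopentanoate
Conditions: NaOMe (5 mol %), MeOH, 0 °C → rt; AcOH quench, distillation
Reagents that add atoms: methanol, CO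
Why: Alkoxide-catalysed retro-Claisen ring opening, in which methoxide adds to a carbonyl of the strained, non-enolisable dione, C–C cleavage releases the ring strain and methanol protonates the enolate, catalytic base and low temperature preventing a second cleavage to methyl isobutyrate.

Step 5
Reactants: 6 (4S)-5,7-bis(benzyloxy)-8-methyl-4-(2-phenylethyl)chroman-2-one; 8 methyl 2,2,4-trimethyl-3-oxopentanoate
Product: 11 2-{(1R)-1-[4,6-bis(benzyloxy)-2-hydroxy-3-methylphenyl]-3-phenylpropyl}-3-hydroxy-4,4,6,6-tetramethylcyclohex-2-ene-1,5-dione, via lithium enolate 9 (not isolated), via open-chain diketo ester 10 (not isolated)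
Conditions: 8 (3.1 equiv), LiN(i-Pr)2 (3.0 equiv), THF, −78 → 0 °C; 6 in THF added slowly at −78 °C, → rt, then 40 °C; cold 1 M HCl
Reagents that add atoms: none
Why: Mechanism: carbon attack of the fully substituted enolate 9 on C-2 of 6 gives a tetrahedral adduct that collapses with loss of the aryloxide (crossed Claisen acylation, aryl ester as donor), so 10 arises as its lithium phenoxide; spare 9 then deprotonates 10 at the former C-3 methylene, its sole acidic C–H site, and this enolate displaces methoxide from the ester. The closest known chemistry is C-acylation of this very enolate by an acyl chloride followed by base-induced Dieckmann cyclisation to the tetramethylcyclohexanetrione, together with the opening of dihydrocoumarins by lithium enolates. The six-membered ring closes in the 6-exo-trig mode. No stereocentre is created: C-4 of 6 is never alpha to a carbonyl, has no leaving group on a neighbouring atom, and ends up next to a triketonate whose C-2 is already deprotonated and therefore cannot depart in a retro-Michael sense, so S in 6 maps onto R in 11 by a change of priorities only. The selectivity required is acyl transfer to carbon in preference to proton abstraction from C-3 of 6 and to O-acylation; slow addition of 6 to a threefold excess of 9 keeps free lactone scarce and so starves self-condensation, proton exchange and O-acylation are both reversible (the phenoxide cleaves any enol ester, and an aryl ester enolate remains an acyl donor through the E1cB pathway), and the aryloxide is a much better leaving group than an alkoxide. The doubly stabilised triketonate is the only thermodynamic sink, so these equilibria should drain into 11.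

Step 6
Reactants: 11 2-{(1R)-1-[4,6-bis(benzyloxy)-2-hydroxy-3-methylphenyl]-3-phenylpropyl}-3-hydroxy-4,4,6,6-tetramethylcyclohex-2-ene-1,5-dione
Product: 12 3-hydroxy-4,4,6,6-tetramethyl-2-[(1R)-3-phenyl-1-(2,4,6-trihydroxy-3-methylphenyl)propyl]cyclohex-2-ene-1,5-dione
Conditions: H2 (1 atm), 10% Pd/C, EtOAc–MeOH, rt; handled under argon
Reagents that add atoms: none
Why: Catalytic hydrogenolysis of aryl benzyl ethers under neutral conditions, to which the enolised triketone, the phenyl rings and the C–C bonds at the methine are inert, so the configuration is kept.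

Step 7
Reactants: 12 3-hydroxy-4,4,6,6-tetramethyl-2-[(1R)-3-phenyl-1-(2,4,6-trihydroxy-3-methylphenyl)propyl]cyclohex-2-ene-1,5-dione; 13 3-phenylpropanoyl chloride
Product: 14 3-hydroxy-4,4,6,6-tetramethyl-2-{(1R)-3-phenyl-1-[2,4,6-trihydroxy-3-methyl-5-(3-phenylpropanoyl)phenyl]propyl}cyclohex-2-ene-1,5-dione (CNP0236721.1)
Conditions: TiCl4 (4 equiv), CH2Cl2, −40 °C, then 13 (1.2 equiv), → 0 °C; ice-cold 1 M HCl
Reagents that add atoms: none
Why: Friedel–Crafts acylation at the single unsubstituted ring carbon, which two ortho oxygens and one para oxygen make far more nucleophilic than either phenyl ring, while TiCl4 holds the phenols and the triketone as titanium phenoxides and diketonate so that acyl transfer should go to carbon at a temperature where neither water loss between phenol and enol nor cleavage at the methine competes, the stereocentre not being involved.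

Compound list
1 | 2-methylphloroglucinol | Cc1c(O)cc(O)cc1O | starting material
2 | ethyl 3-oxo-5-phenylpentanoate | CCOC(=O)CC(=O)CCc1ccccc1 | starting material
3 | 5,7-dihydroxy-8-methyl-4-(2-phenylethyl)-2H-chromen-2-one | O=C1C=C(CCc2ccccc2)c2c(O)cc(O)c(C)c2O1 | intermediate
4 | 5,7-bis(benzyloxy)-8-methyl-4-(2-phenylethyl)-2H-chromen-2-one | O=C1C=C(CCc2ccccc2)c2c(OCc3ccccc3)cc(OCc3ccccc3)c(C)c2O1 | intermediate
5 | (4S)-5,7-bis(benzyloxy)-8-methyl-4-(2-phenylethyl)-2-[(4,4,5,5-tetramethyl-1,3,2-dioxaborolan-2-yl)oxy]-4H-chromene (boron enolate, not isolated) | CC1(C)OB(OC2=C[C@H](CCc3ccccc3)c3c(OCc4ccccc4)cc(OCc4ccccc4)c(C)c3O2)OC1(C)C | intermediate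
6 | (4S)-5,7-bis(benzyloxy)-8-methyl-4-(2-phenylethyl)chroman-2-one | O=C1C[C@H](CCc2ccccc2)c2c(OCc3ccccc3)cc(OCc3ccccc3)c(C)c2O1 | intermediate
7 | 2,2,4,4-tetramethylcyclobutane-1,3-dione | CC1(C)C(=O)C(C)(C)C1=O | starting material
8 | methyl 2,2,4-trimethyl-3-oxopentanoate | COC(=O)C(C)(C)C(=O)C(C)C | intermediate
9 | methyl 3-lithiooxy-2,2,4-trimethylpent-3-enoate (lithium enolate of 8, not isolated) | COC(=O)C(C)(C)C([O-])=C(C)C.[Li+] | intermediate
10 | methyl (7S)-7-[4,6-bis(benzyloxy)-2-hydroxy-3-methylphenyl]-2,2,4,4-tetramethyl-3,5-dioxo-9-phenylnonanoate (present as lithium phenoxide, not isolated) | COC(=O)C(C)(C)C(=O)C(C)(C)C(=O)C[C@H](CCc1ccccc1)c1c(OCc2ccccc2)cc(OCc2ccccc2)c(C)c1O | intermediate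
11 | 2-{(1R)-1-[4,6-bis(benzyloxy)-2-hydroxy-3-methylphenyl]-3-phenylpropyl}-3-hydroxy-4,4,6,6-tetramethylcyclohex-2-ene-1,5-dione (2-substituted syncarpic acid, enol form) | Cc1c(OCc2ccccc2)cc(OCc2ccccc2)c([C@@H](CCc2ccccc2)C2=C(O)C(C)(C)C(=O)C(C)(C)C2=O)c1O | intermediate
12 | 3-hydroxy-4,4,6,6-tetramethyl-2-[(1R)-3-phenyl-1-(2,4,6-trihydroxy-3-methylphenyl)propyl]cyclohex-2-ene-1,5-dione | Cc1c(O)cc(O)c([C@@H](CCc2ccccc2)C2=C(O)C(C)(C)C(=O)C(C)(C)C2=O)c1O | intermediate
13 | 3-phenylpropanoyl chloride | O=C(Cl)CCc1ccccc1 | starting material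
14 | 3-hydroxy-4,4,6,6-tetramethyl-2-{(1R)-3-phenyl-1-[2,4,6-trihydroxy-3-methyl-5-(3-phenylpropanoyl)phenyl]propyl}cyclohex-2-ene-1,5-dione (CNP0236721.1) | Cc1c(O)c(C(=O)CCc2ccccc2)c(O)c([C@@H](CCc2ccccc2)C2=C(O)C(C)(C)C(=O)C(C)(C)C2=O)c1O | target

Total step count: 7. Longest linear sequence: 6 (steps 1, 2, 3, 5, 6, 7).

Steps most likely to fail

Step 5. Proton transfer from the lactone methylene to the hindered enolate may outrun C–C bond formation, which would leave lactone self-condensation or mere recovery of both partners.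
- The fallback sets out from 6 and comes back at 12.
- It forms the same two ring bonds, but it replaces the lactone by an open-chain acyl chloride, the donor class for which C-acylation of 9 is established, and closes the ring in a separate operation.
- NaOH in aqueous THF opens 6 to disodium (3S)-3-[4,6-bis(benzyloxy)-3-methyl-2-oxidophenyl]-5-phenylpentanoate F1.
- BnBr in DMF caps F1 on both oxygens to give benzyl (3S)-5-phenyl-3-[2,4,6-tris(benzyloxy)-3-methylphenyl]pentanoate F2.
- LiOH frees (3S)-5-phenyl-3-[2,4,6-tris(benzyloxy)-3-methylphenyl]pentanoic acid F3.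
- (COCl)2 with catalytic DMF gives (3S)-5-phenyl-3-[2,4,6-tris(benzyloxy)-3-methylphenyl]pentanoyl chloride F4.
- Addition of F4 to 9 in THF at −78 °C should give methyl (7S)-2,2,4,4-tetramethyl-3,5-dioxo-9-phenyl-7-[2,4,6-tris(benzyloxy)-3-methylphenyl]nonanoate F5.
- KOt-Bu in THF closes F5 in a Dieckmann condensation to 3-hydroxy-4,4,6,6-tetramethyl-2-{(1R)-3-phenyl-1-[2,4,6-tris(benzyloxy)-3-methylphenyl]propyl}cyclohex-2-ene-1,5-dione F6.
- Hydrogenolysis (H2, 10% Pd/C) of the three benzyl ethers then gives 12.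

Step 7. Three processes may compete: acyl transfer to an enol or phenol oxygen instead of the ring carbon, loss of water between an ortho phenol and the activated enol, and Lewis acid ionisation of the benzylic C–C bond with erosion of enantiopurity.
- The fallback sets out from 6 and comes back at 14.
- It replaces electrophilic acylation by acylation of an aryllithium, so that no acid meets the phenol–enol pair.
- NBS in MeCN at 0 °C brominates the only free arene carbon of 6 to (4S)-5,7-bis(benzyloxy)-6-bromo-8-methyl-4-(2-phenylethyl)chroman-2-one F7.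
- The conditions of step 5 take F7 through methyl (7S)-7-[4,6-bis(benzyloxy)-5-bromo-2-hydroxy-3-methylphenyl]-2,2,4,4-tetramethyl-3,5-dioxo-9-phenylnonanoate F8, which is not isolated, to 2-{(1R)-1-[4,6-bis(benzyloxy)-5-bromo-2-hydroxy-3-methylphenyl]-3-phenylpropyl}-3-hydroxy-4,4,6,6-tetramethylcyclohex-2-ene-1,5-dione F9.
- MeLi (2 equiv, THF, −78 °C) removes the two acidic protons, and t-BuLi (2 equiv) exchanges bromine for lithium to give the aryllithium dilithium salt of the debrominated triketone F10.
- N-methoxy-N-methyl-3-phenylpropanamide converts F10 into 2-{(1R)-1-[4,6-bis(benzyloxy)-2-hydroxy-3-methyl-5-(3-phenylpropanoyl)phenyl]-3-phenylpropyl}-3-hydroxy-4,4,6,6-tetramethylcyclohex-2-ene-1,5-dione F11.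
- Hydrogenolysis (H2, 10% Pd/C) of F11 gives 14.

Step 3. Hydride delivery to the crowded C-4, which lies peri to a benzyloxy group, may be slow or poorly face-selective, and the lactone may be reduced further.
- The fallback sets out from 1 and comes back at 6.
- It creates the stereocentre by C–C instead of C–H bond formation.
- Compound 1 and ethyl propiolate (ZnCl2, 100 °C, Pechmann-type condensation) give 5,7-dihydroxy-8-methyl-2H-chromen-2-one F12.
- BnBr and K2CO3 in DMF give 5,7-bis(benzyloxy)-8-methyl-2H-chromen-2-one F13.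
- Copper-catalysed asymmetric conjugate addition of 2-phenylethylmagnesium bromide follows (CuBr·SMe2, a Josiphos-type ferrocenyl bisphosphine of the antipode that gives 4S, t-BuOMe, −75 °C). It gives the bromomagnesium enolate of 6 F14, which aqueous NH4Cl protonates to 6.

Further compounds
F1 | step 5 | disodium (3S)-3-[4,6-bis(benzyloxy)-3-methyl-2-oxidophenyl]-5-phenylpentanoate | [Na+].[Na+].[O-]C(=O)C[C@H](CCc1ccccc1)c1c(OCc2ccccc2)cc(OCc2ccccc2)c(C)c1[O-]
F2 | step 5 | benzyl (3S)-5-phenyl-3-[2,4,6-tris(benzyloxy)-3-methylphenyl]pentanoate | O=C(OCc1ccccc1)C[C@H](CCc1ccccc1)c1c(OCc2ccccc2)cc(OCc2ccccc2)c(C)c1OCc1ccccc1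
F3 | step 5 | (3S)-5-phenyl-3-[2,4,6-tris(benzyloxy)-3-methylphenyl]pentanoic acid | OC(=O)C[C@H](CCc1ccccc1)c1c(OCc2ccccc2)cc(OCc2ccccc2)c(C)c1OCc1ccccc1
F4 | step 5 | (3S)-5-phenyl-3-[2,4,6-tris(benzyloxy)-3-methylphenyl]pentanoyl chloride | ClC(=O)C[C@H](CCc1ccccc1)c1c(OCc2ccccc2)cc(OCc2ccccc2)c(C)c1OCc1ccccc1
F5 | step 5 | methyl (7S)-2,2,4,4-tetramethyl-3,5-dioxo-9-phenyl-7-[2,4,6-tris(benzyloxy)-3-methylphenyl]nonanoate | COC(=O)C(C)(C)C(=O)C(C)(C)C(=O)C[C@H](CCc1ccccc1)c1c(OCc2ccccc2)cc(OCc2ccccc2)c(C)c1OCc1ccccc1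
F6 | step 5 | 3-hydroxy-4,4,6,6-tetramethyl-2-{(1R)-3-phenyl-1-[2,4,6-tris(benzyloxy)-3-methylphenyl]propyl}cyclohex-2-ene-1,5-dione | Cc1c(OCc2ccccc2)cc(OCc2ccccc2)c([C@@H](CCc2ccccc2)C2=C(O)C(C)(C)C(=O)C(C)(C)C2=O)c1OCc1ccccc1
F7 | step 7 | (4S)-5,7-bis(benzyloxy)-6-bromo-8-methyl-4-(2-phenylethyl)chroman-2-one | O=C1C[C@H](CCc2ccccc2)c2c(OCc3ccccc3)c(Br)c(OCc3ccccc3)c(C)c2O1
F8 | step 7 | methyl (7S)-7-[4,6-bis(benzyloxy)-5-bromo-2-hydroxy-3-methylphenyl]-2,2,4,4-tetramethyl-3,5-dioxo-9-phenylnonanoate | COC(=O)C(C)(C)C(=O)C(C)(C)C(=O)C[C@H](CCc1ccccc1)c1c(OCc2ccccc2)c(Br)c(OCc2ccccc2)c(C)c1O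
F9 | step 7 | 2-{(1R)-1-[4,6-bis(benzyloxy)-5-bromo-2-hydroxy-3-methylphenyl]-3-phenylpropyl}-3-hydroxy-4,4,6,6-tetramethylcyclohex-2-ene-1,5-dione | Cc1c(OCc2ccccc2)c(Br)c(OCc2ccccc2)c([C@@H](CCc2ccccc2)C2=C(O)C(C)(C)C(=O)C(C)(C)C2=O)c1O
F10 | step 7 | aryllithium dilithium salt of the debrominated triketone (lithium at the former C–Br carbon, lithium phenoxide, lithium triketonate) | Cc1c(OCc2ccccc2)c([Li])c(OCc2ccccc2)c([C@@H](CCc2ccccc2)C2=C([O-])C(C)(C)C(=O)C(C)(C)C2=O)c1[O-].[Li+].[Li+]
F11 | step 7 | 2-{(1R)-1-[4,6-bis(benzyloxy)-2-hydroxy-3-methyl-5-(3-phenylpropanoyl)phenyl]-3-phenylpropyl}-3-hydroxy-4,4,6,6-tetramethylcyclohex-2-ene-1,5-dione | Cc1c(OCc2ccccc2)c(C(=O)CCc2ccccc2)c(OCc2ccccc2)c([C@@H](CCc2ccccc2)C2=C(O)C(C)(C)C(=O)C(C)(C)C2=O)c1O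
F12 | step 3 | 5,7-dihydroxy-8-methyl-2H-chromen-2-one | O=C1C=Cc2c(O)cc(O)c(C)c2O1
F13 | step 3 | 5,7-bis(benzyloxy)-8-methyl-2H-chromen-2-one | O=C1C=Cc2c(OCc3ccccc3)cc(OCc3ccccc3)c(C)c2O1
F14 | step 3 | bromomagnesium enolate of 6 | Br[Mg]OC1=C[C@H](CCc2ccccc2)c2c(OCc3ccccc3)cc(OCc3ccccc3)c(C)c2O1
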